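## The problem

The target, 6-hydroxy-7-methoxy-3-(2,4,5-trimethoxyphenyl)-4H-chromen-4-one (8), is an isoflavone: a benzopyran-4-one (rings A and C) carrying ring B on C3. It has no stereocentre and the C3–C1' axis is not configurationally stable, so the task is one of connectivity and chemoselectivity only. The bond that defines the class, C3–C1', joins two electron-rich sp2 carbons between the 2'-methoxy group and the C4 carbonyl; the customary answers either bring it in ready-made in an arylacetic acid or make it from two partners that each need a handle at exactly these positions. Ring A is oxygenated at C8a (O1), C7 and C6, with O1 and the 6-OH para to each other, so every open-chain precursor is a hydroquinone derivative and is easily oxidised. One oxygen of five is a free phenol, and it must stay distinguishable from the first step, because no late demethylation could single out O6 among the 7-, 2'-, 4'- and 5'-methyl ethers. Ring C is a vinylogous ester whose C2 is opened by hydroxide, alkoxide and amines and whose C2=C3 bond can be hydrogenated, and ring B is an easily oxidised trialkoxybenzene. The feature that the plan exploits is that both ends of the C3–C1' bond are the native nucleophilic C–H positions of simple π-systems. C3 is the α-carbon of the vinylogous ester O1–C2=C3–C4=O (and of the vinylogous amide N–C2=C3–C4=O in a ring-opened enaminone), and C1' lies para to the 4'-methoxy and ortho to the 2'-methoxy group, which makes it C5 of 1,2,4-trimethoxybenzene (5), the position at which that arene is attacked by electrophiles and at which its radical cation couples. The bond can therefore be made by removing two hydrogens, with no halide or metal on either carbon.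

## Retrosynthesis

**8 ⇒ 7.** The O6–acyl bond of a pivalate is cut. An ester is preferred to a benzyl or silyl ether for two reasons: it makes the hydroquinone-type ring A a poor electron donor during the oxidative key step, and its removal needs no hydrogenation near C2=C3. The forward reaction must cleave a hindered aryl ester without adding a nucleophile to C2 of ring C.

**7 ⇒ 4 + 5 (key disconnection).** Two bonds are cut together: C3–C1' between rings C and B, and O1–C2 of ring C. Cutting only C3–C1' at the chromone stage would call for a halide on one carbon and a metal on the other. Cutting only O1–C2 would require ring B to sit already on the carbon chain. Cutting both leads to enaminone 4, in which the future C3 is the α-carbon of a vinylogous amide, the strongest carbon nucleophile this skeleton offers, and to the unfunctionalised arene 5. Ring closure follows the C–C bond formation by itself, because the phenolic oxygen sits next to the amine-bearing β-carbon. The precursors are far simpler than 7: 4 has one ring and a three-carbon chain, and 5 is a bulk arene with no handle. The forward reaction has to remove one hydrogen from each partner and the amino group from 4. It needs cross-coupling instead of homo-coupling, reaction of 5 at C5 only, and oxidation of neither ring A nor the product.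

**4 ⇒ 3.** The C2=C3 double bond and the C2–N bond are cut, which takes the chain back to the methyl ketone 3 and a one-carbon amide acetal. The alternative of building the chain by a Claisen formylation would need strong base, which the ester of 3 would not survive. The forward condensation must leave the pivalate and the chelated phenol untouched.

**3 ⇒ 2.** The ester bond is cut. The two hydroxyl groups of 2 differ by themselves: the 2-OH is hydrogen-bonded to the ketone, the 5-OH is free, so one equivalent of a hindered acylating agent should find only the latter. No separate differentiation step is needed.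

**2 ⇒ 1.** The aryl–acyl bond (the future C4–C4a) is cut, which leads to methoxyhydroquinone 1 and an acetyl donor. In 1 only one carbon is both para to the methoxy group and ortho to a hydroxyl, and that carbon is the one needed. The oxygenation pattern of ring A, including the free O6 and the methylated O7, is therefore bought with the starting material.

## Roads not taken

Alternative 1: The most obvious route cuts C4–C4a and the one-carbon unit C2, and carries the C3–C1' bond in from the start. Friedel–Crafts acylation of 1 with (2,4,5-trimethoxyphenyl)acetic acid A2 would give the deoxybenzoin A1, and formylative ring closure would give 8. This is short and reliable on paper. It was not chosen for three reasons.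
- A2 is not a commodity. It has to be made from 5 by attaching a two-carbon chain at the very carbon that the chosen plan uses directly as C–H, so the count from 1 and 5 is no lower.
- A1 is a free hydroquinone with a doubly activated methylene and has to be made in hot Lewis acid. The one-carbon closure then has to discriminate the 5-OH, which an amide acetal methylates and chloroiminium reagents formylate or sulfonylate, so protection steps return.
- The key bond is not made at all but inherited, so the route offers no convergent, late union of the two rings.

Alternative 2: Cut only C3–C1' and join a 3-halochromone to an arylmetal. Iodocyclisation of 4 would give 3-iodochromone A3, and Suzuki–Miyaura coupling with (2,4,5-trimethoxyphenyl)boronic acid A4 would give 7. It puts iodine on C3 and boron on C1', the two carbons that are already the nucleophilic positions of their π-systems, only to remove both again. It is one step longer than the chosen route. A4 is an ortho-alkoxy, very electron-rich boronic acid that is prone to protodeboronation under the aqueous base, and that base also threatens C2 of ring C and the ester. It is kept as the fallback for the key step.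

Alternative 3: Make C3–C1' by a 1,2-aryl shift, as in the biosynthesis. Claisen–Schmidt condensation of 2 (after 5-O-benzylation, since the pivalate of 3 would not survive aqueous KOH) with 2,4,5-trimethoxybenzaldehyde A6 would give 2'-hydroxychalcone A5. Oxidative rearrangement with Tl(NO3)3 or PhI(OAc)2 in methanol would move ring B from the β- to the α-carbon and give acetal A7, and acid would close ring C. The electron-rich ring B migrates well, but the plan is weaker on three counts.
- The oxidant meets an alkoxyphenol ring A and a trialkoxybenzene ring B, both of which compete with the alkene.
- The free 2'-OH of A5 diverts material to flavanone and aurone.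
- The sequence needs benzylation, aldol condensation, rearrangement, ring closure and debenzylation, two steps more than the chosen route, with A6 itself derived from 5 by formylation and with a toxic thallium salt or a stoichiometric iodane.

Key step: step 4

Remark: 8 has no stereocentre; 1 and 5 are taken as purchased; HFIP is 1,1,1,3,3,3-hexafluoropropan-2-ol and DMF-DMA is N,N-dimethylformamide dimethyl acetal.

## Route

Step 1
Reactants: 1 methoxyhydroquinone (2-methoxybenzene-1,4-diol)
Product: 2 1-(2,5-dihydroxy-4-methoxyphenyl)ethan-1-one
Conditions: AcOH, BF3·OEt2 (3 equiv), 90 °C, N2; then H2O
Reagents that add atoms: acetic acid, CC(=O)O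
Why: Friedel–Crafts (Nencki-type) C-acetylation; the acylating species attacks C5 of 1, the only carbon that is both para to the methoxy group and ortho to a hydroxyl. The product is held as its boron chelate, which should prevent a second acylation.

Step 2
Reactants: 2 1-(2,5-dihydroxy-4-methoxyphenyl)ethan-1-one
Product: 3 5-acetyl-4-hydroxy-2-methoxyphenyl 2,2-dimethylpropanoate (the 5-O-pivalate of 2; the hydroxyl ortho to the acetyl group stays free)
Conditions: PivCl (1.05 equiv), Et3N, CH2Cl2, 0 °C
Reagents that add atoms: pivaloyl chloride, CC(C)(C)C(=O)Cl
Why: Selective O-acylation; the hydroxyl ortho to the ketone is locked in a hydrogen bond and is far less nucleophilic than the free one, so one equivalent of the hindered acid chloride should esterify only the latter. The ester also makes ring A a poorer electron donor for step 4.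

Step 3
Reactants: 3 5-acetyl-4-hydroxy-2-methoxyphenyl 2,2-dimethylpropanoate
Product: 4 5-[(2E)-3-(dimethylamino)prop-2-enoyl]-4-hydroxy-2-methoxyphenyl 2,2-dimethylpropanoate
Conditions: DMF-DMA (1.5 equiv), toluene, 80 °C
Reagents that add atoms: N,N-dimethylformamide dimethyl acetal, COC(OC)N(C)C
Why: Condensation of the methyl ketone with an amide acetal (enaminone formation) gives the E vinylogous amide. The chelated phenol is not methylated under these conditions, and the hindered pivalate should resist the methanol that is released.

Step 4
Reactants: 4 5-[(2E)-3-(dimethylamino)prop-2-enoyl]-4-hydroxy-2-methoxyphenyl 2,2-dimethylpropanoate; 5 1,2,4-trimethoxybenzene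
Product: 7 7-methoxy-4-oxo-3-(2,4,5-trimethoxyphenyl)-4H-chromen-6-yl 2,2-dimethylpropanoate, via α-aryl enaminone 6 (not isolated)
Conditions: undivided cell, graphite anode, Pt cathode, constant current (about 2.2 F per mol of 4), 5 (2 equiv), nBu4NBF4, MeCN/HFIP 9:1, rt; then AcOH, 50 °C
Reagents that add atoms: none
Why: Proposed new method: anodic dehydrogenative C–H/C–H cross-coupling of an enaminone with an arene, followed in the same pot by chromone annulation. One-electron oxidation at the anode of 5 (oxidation potential near +1.1 V against SCE) or of the vinylogous amide of 4, which should lie close to it, gives a radical cation that is captured by the other, neutral partner; either order joins the same two atoms, the α-carbon of 4 (the future C3) and C5 of 5. Loss of a second electron and of the ring proton rearomatises ring B and gives α-aryl enaminone 6; its chelated phenolic oxygen then adds to the β-carbon (6-endo-trig conjugate addition to the vinylogous amide, or 6-exo-trig if it happens at the iminium stage) and expels dimethylamine, which closes ring C at O1–C2, while the cathode turns the released protons into H2, so no chemical oxidant is used. The closest known reaction types are the anodic cross-coupling of electron-rich arenes through arene radical cations in HFIP-containing electrolytes, the capture of alkoxyarene radical cations by β-dicarbonyl carbon nucleophiles, and the electrochemical C3-functionalisation with ring closure of o-hydroxyaryl enaminones by sulfur, selenium and halogen partners. Site selectivity in 5 is set by its substitution: C5 is para to the C2 methoxy and ortho to the C4 methoxy group, whereas C3 is wedged between two methoxy groups and C6 is activated by only one. Cross-coupling in preference to homo-coupling rests on the enaminone α-carbon being a far stronger π-nucleophile than neutral 5; chemoselectivity rests on the pivalate, which makes the hydroquinone-type ring A a poor donor, and on the product itself, whose ring B has lost its reactive position and carries an electron-poor chromonyl group. No stereocentre is formed.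

Step 5
Reactants: 7 7-methoxy-4-oxo-3-(2,4,5-trimethoxyphenyl)-4H-chromen-6-yl 2,2-dimethylpropanoate
Product: 8 6-hydroxy-7-methoxy-3-(2,4,5-trimethoxyphenyl)-4H-chromen-4-one
Conditions: K2CO3 (2 equiv), MeOH, rt; then 1 M HCl
Reagents that add atoms: none
Why: Base-mediated transesterification (methanolysis) of the aryl ester. The phenoxide that forms at C6 should make ring C less prone to addition at C2, and no reducing agent comes near C2=C3.

## Compound list

1 | methoxyhydroquinone (2-methoxybenzene-1,4-diol) | COc1cc(O)ccc1O | starting material
2 | 1-(2,5-dihydroxy-4-methoxyphenyl)ethan-1-one | CC(=O)c1cc(O)c(OC)cc1O | intermediate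
3 | 5-acetyl-4-hydroxy-2-methoxyphenyl 2,2-dimethylpropanoate | CC(=O)c1cc(OC(=O)C(C)(C)C)c(OC)cc1O | intermediate
4 | 5-[(2E)-3-(dimethylamino)prop-2-enoyl]-4-hydroxy-2-methoxyphenyl 2,2-dimethylpropanoate | CN(C)/C=C/C(=O)c1cc(OC(=O)C(C)(C)C)c(OC)cc1O | intermediate
5 | 1,2,4-trimethoxybenzene | COc1ccc(OC)c(OC)c1 | starting material
6 | 5-[(2E)-3-(dimethylamino)-2-(2,4,5-trimethoxyphenyl)prop-2-enoyl]-4-hydroxy-2-methoxyphenyl 2,2-dimethylpropanoate (α-aryl enaminone, configurationally labile) | CN(C)/C=C(\c1cc(OC)c(OC)cc1OC)C(=O)c1cc(OC(=O)C(C)(C)C)c(OC)cc1O | intermediate (not isolated)
7 | 7-methoxy-4-oxo-3-(2,4,5-trimethoxyphenyl)-4H-chromen-6-yl 2,2-dimethylpropanoate | COc1cc2occ(-c3cc(OC)c(OC)cc3OC)c(=O)c2cc1OC(=O)C(C)(C)C | intermediate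
8 | 6-hydroxy-7-methoxy-3-(2,4,5-trimethoxyphenyl)-4H-chromen-4-one | COc1cc2occ(-c3cc(OC)c(OC)cc3OC)c(=O)c2cc1O | target

## Step count and risk

Total step count: 5. Longest linear sequence: 5 steps (1 → 2 → 3 → 4 → 7 → 8); arene 5 enters unchanged in step 4.

**Step 4 (key step, bears the label "Proposed new method:").** Three things are most likely to go wrong.
- The radical cation of 5 may homo-couple with neutral 5 before 4 captures it.
- Ring closure of 4 to the 3-unsubstituted chromone, induced by HFIP or by anodically generated acid, may come before the C–C bond is made and remove the strong carbon nucleophile.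
- The released dimethylamine may be oxidised at the anode or may attack the ester.

Fallback with known chemistry, from 4 back to 7: iodocyclisation of 4 with I2 in CHCl3 at rt should give 3-iodo-7-methoxy-4-oxo-4H-chromen-6-yl 2,2-dimethylpropanoate F1 (identical with A3). This proceeds by electrophilic iodination of the enaminone α-carbon, ring closure and loss of dimethylamine. Suzuki–Miyaura coupling of F1 with purchased boronic acid A4 (Pd(OAc)2, SPhos, K3PO4, toluene/H2O, 80 °C) should then give 7. This costs one step and gives up the C–H/C–H union, but leaves the rest of the route unchanged.

**Step 3.** Most likely to go wrong: transesterification of the aryl pivalate by the methoxide that the amide acetal releases, followed by O-methylation of the freed phenoxide, which would erase the difference between O6 and the methyl ethers.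

Fallback, from 2 back to 8: the ester is replaced by an ether.
- BnBr and K2CO3 in acetone should alkylate only the non-chelated hydroxyl of 2 and give 1-[5-(benzyloxy)-2-hydroxy-4-methoxyphenyl]ethan-1-one F2.
- DMF-DMA then gives (2E)-1-[5-(benzyloxy)-2-hydroxy-4-methoxyphenyl]-3-(dimethylamino)prop-2-en-1-one F3, which has no group that methoxide can cleave.
- F3 is coupled with 5 under the conditions of step 4 (or through the iodocyclisation and Suzuki–Miyaura detour above) to 6-(benzyloxy)-7-methoxy-3-(2,4,5-trimethoxyphenyl)-4H-chromen-4-one F4.
- Hydrogenolysis (H2, Pd/C, EtOAc, rt, stopped after one equivalent) gives 8.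

The price is a more easily oxidised ring A in the anodic step and a hydrogenolysis that must be stopped before C2=C3 is reduced.

**Step 5.** Most likely to go wrong: conjugate addition of methoxide or adventitious hydroxide to C2 of ring C, with ring opening and loss of the C2 carbon, in competition with a slow methanolysis of the hindered ester.

Fallback, from 7 back to 8: the ring opening is made deliberate. Hot aqueous-ethanolic KOH under argon removes both the pivalate and C2 (as formate) and should give the deoxybenzoin 1-(2,5-dihydroxy-4-methoxyphenyl)-2-(2,4,5-trimethoxyphenyl)ethan-1-one F5 (identical with A1). One-carbon ring closure of F5 with DMF, BF3·OEt2 and MsCl, a method that tolerates free phenols, puts C2 back and gives 8.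

**Step 1.** Most likely to go wrong: air oxidation of the unprotected hydroquinone to the quinone in hot Lewis acid, and O-acetylation that stops short of C-acylation.

Fallback, from 1 back to 2: both hydroxyls are acetylated first (Ac2O, pyridine) to give 2-methoxy-1,4-phenylene diacetate F6, which is no longer a hydroquinone. Fries rearrangement (BF3·OEt2, AcOH, 100 °C) moves one acetyl group to the carbon para to the methoxy group and should give 5-acetyl-4-hydroxy-2-methoxyphenyl acetate F7. HCl in MeOH removes the remaining acetate and gives 2.

## Further compounds

F1 | step 4 | 3-iodo-7-methoxy-4-oxo-4H-chromen-6-yl 2,2-dimethylpropanoate | COc1cc2occ(I)c(=O)c2cc1OC(=O)C(C)(C)C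
F2 | step 3 | 1-[5-(benzyloxy)-2-hydroxy-4-methoxyphenyl]ethan-1-one | CC(=O)c1cc(OCc2ccccc2)c(OC)cc1O
F3 | step 3 | (2E)-1-[5-(benzyloxy)-2-hydroxy-4-methoxyphenyl]-3-(dimethylamino)prop-2-en-1-one | CN(C)/C=C/C(=O)c1cc(OCc2ccccc2)c(OC)cc1O
F4 | step 3 | 6-(benzyloxy)-7-methoxy-3-(2,4,5-trimethoxyphenyl)-4H-chromen-4-one | COc1cc2occ(-c3cc(OC)c(OC)cc3OC)c(=O)c2cc1OCc1ccccc1
F5 | step 5 | 1-(2,5-dihydroxy-4-methoxyphenyl)-2-(2,4,5-trimethoxyphenyl)ethan-1-one | COc1cc(O)c(C(=O)Cc2cc(OC)c(OC)cc2OC)cc1O
F6 | step 1 | 2-methoxy-1,4-phenylene diacetate | COc1cc(OC(C)=O)ccc1OC(C)=O
F7 | step 1 | 5-acetyl-4-hydroxy-2-methoxyphenyl acetate | CC(=O)Oc1cc(C(C)=O)c(O)cc1OC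
A1 | alternative 1 | 1-(2,5-dihydroxy-4-methoxyphenyl)-2-(2,4,5-trimethoxyphenyl)ethan-1-one | COc1cc(O)c(C(=O)Cc2cc(OC)c(OC)cc2OC)cc1O
A2 | alternative 1 | (2,4,5-trimethoxyphenyl)acetic acid | COc1cc(OC)c(CC(=O)O)cc1OC
A3 | alternative 2 | 3-iodo-7-methoxy-4-oxo-4H-chromen-6-yl 2,2-dimethylpropanoate | COc1cc2occ(I)c(=O)c2cc1OC(=O)C(C)(C)C
A4 | alternative 2 | (2,4,5-trimethoxyphenyl)boronic acid | COc1cc(OC)c(B(O)O)cc1OC
A5 | alternative 3 | (2E)-1-[5-(benzyloxy)-2-hydroxy-4-methoxyphenyl]-3-(2,4,5-trimethoxyphenyl)prop-2-en-1-one | COc1cc(O)c(C(=O)/C=C/c2cc(OC)c(OC)cc2OC)cc1OCc1ccccc1
A6 | alternative 3 | 2,4,5-trimethoxybenzaldehyde | COc1cc(OC)c(C=O)cc1OC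
A7 | alternative 3 | 1-[5-(benzyloxy)-2-hydroxy-4-methoxyphenyl]-3,3-dimethoxy-2-(2,4,5-trimethoxyphenyl)propan-1-one (racemic) | COc1cc(O)c(C(=O)C(C(OC)OC)c2cc(OC)c(OC)cc2OC)cc1OCc1ccccc1
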